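Read the solid column of the earlier run first, before fitting anything to the target.

- blue: solid substrate 0.49 M; partner 0.98 M; run made earlier
- flask: solid substrate 0.49 M; partner 0.490 M; time 20 min

blue run (percent of the solid substrate charged)

| time / min | target / % | solid substrate / % |
|---|---|---|
| 1.00 | 15 | 25 |
| 2.00 | 8 | 2 |
| 3.00 | 1 | 0 |
| 4.00 | 0 | 1 |
| 5.00 | 0 | 0 |
| 6.00 | 2 | 1 |

(scatter of a reading: 1.5 percentage points)

- in percentages every species weighs as the solid substrate in it: one homo product or homo dimer counts as two
- as a solid, counted per litre of solution: solid substrate
- steps under discussion: partner -> second intermediate; 2 starting material -> homo dimer; target -> over-reaction product; starting material -> open intermediate; 2 open intermediate -> homo product; open intermediate + second intermediate -> target; solid substrate <-> starting material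
- at the start none of the solid substrate is in solution

- time, not beyond 20 min, at which the flask holds most target
- the amount of target, in percent of the solid substrate charged, at that time
- earliest time at which at least nineteen twentieths of that best amount are there, in min
- latest time at which they still are, in min

In the blue run the solid substrate stood at 25% after 1.00 min. A fall by constant fractions would have left 6.25% after 2.00 min, but the reading there was 2%, with a scatter of 1.5 percentage points, so I took the loss as steady. A steady loss from the first reading ends at 1.33 min. I called this the clearance time, the moment the solid is used up and the feed into solution stops.

Then I turned the settings one by one. The time limit of 20 min is far longer than the clearance time, so I did not expect it to cut off the peak. The solid charge stayed at 0.49 M, as in the blue run, so I kept the clearance time. The partner went from 0.98 M to 0.490 M, half. Target in proportion to partner would bring the blue reading of 15% down to 7.50%, which I held as my low guess for the best amount.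

The forecast gave 9.5% (6% to 14%) at 1.1 min (0.7 min to 1.6 min), with the window from 0.9 min to 1.35 min, on the ground that “peak timing barely moves, perhaps slightly later”. My clearance time lay later than its peak.

The flask held most target, 11.5%, at 1.35 min, and the window asked for ran from 1.11 min to 1.53 min.

    partner → second intermediate (k = 0.0110 s⁻¹)
    2 starting material → homo dimer (k = 1.80 × 10⁻⁴ M⁻¹ s⁻¹)
    target → over-reaction product (k = 0.0620 s⁻¹)
    starting material → open intermediate (k = 0.330 s⁻¹)
    2 open intermediate → homo product (k = 0.00200 M⁻¹ s⁻¹)
    open intermediate + second intermediate → target (k = 0.160 M⁻¹ s⁻¹)
    solid substrate ⇌ starting material, rate k7*(cs7 - [starting material]) while solid is left; crystals form when [starting material] > cs7 (solubility = 0.320 M, k = 0.0200 s⁻¹)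

At the peak at 1.35 min the flask showed solid substrate at 0% and starting material at 3.62%, and the target's half-life by over-reaction, 0.19 min at 0.674 min, was shorter than the clearance time of 1.33 min. The neighbour flask with 0.20 M of solid substrate reckons to a clearance time of 0.543 min, and its best amount of target was 17.8%.

The data are simulated with made-up constants; the scatter is artificial.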